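**Retrosynthetic overview**

1. The target is the tris-angelate of a 7,9,15-triol, so the three esters are made last in one operation. The anti-7,9-diol comes from a tricyclic bis-enone by C7 hydroxylation (conjugate borylation, oxidation) and a hydroxyl-directed reduction at C9.
2. Key disconnection C10–C11: these are the α-carbons of the C9 and C1 ketones, both normally nucleophilic. They are joined by oxidising the bis-enolate of a cis-fused cyclohexenone–cycloheptenone, which closes the cyclobutane (third ring) and fixes C10 and C11.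
3. Ring B (seven-membered, second ring) comes from ring-closing metathesis of a vinyl ketone with the vinyl group on C6; the C1 ketone comes from allylic oxidation.
4. The C4–C10 bond comes from an Eschenmoser–Claisen rearrangement on a ring A cyclohexenol, cis to the C5 side chain. Ring A (first ring) comes from an enamine Michael/aldol annulation of a β-quaternary aldehyde with ethyl vinyl ketone.
5. The C6 quaternary centre comes from a palladium-catalysed asymmetric allylic alkylation of isoprene monoepoxide with dimethyl malonate.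

Assumption: atom labels follow longipinane numbering and are used for open-chain precursors too. C1 is the ketone, C2=C3 the enone alkene (CH3-12 on C3), C4 and C11 the bridgeheads, C5 the cyclobutane CH bearing C6, C6 carries CH3-14 and CH2O-15, C7 and C9 are the oxygenated carbons, C8 is CH2, and C10 carries CH3-13. TBS = tert-butyl(dimethyl)silyl.

**Route**

Step 1
Reactants: 1 2-methyl-2-vinyloxirane (racemic); 2 dimethyl malonate
Product: 3 dimethyl 2-[(2S)-1-hydroxy-2-methylbut-3-en-2-yl]propanedioate
Conditions: Pd2(dba)3·CHCl3 (1 mol%), (S,S)-DACH-naphthyl Trost ligand (3 mol%), CH2Cl2, rt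
Reagents that add atoms: none
Why: Trost asymmetric allylic alkylation run as a dynamic kinetic asymmetric transformation: both epoxide enantiomers pass through interconverting π-allyl intermediates on palladium, and the alkoxide-guided malonate attacks the substituted terminus to set the C6 quaternary centre (the ligand antipode would give ent-3, so the sense is confirmed on the first run).

Step 2
Reactants: 3 dimethyl 2-[(2S)-1-hydroxy-2-methylbut-3-en-2-yl]propanedioate
Product: 4 dimethyl 2-[(2S)-1-(TBS-oxy)-2-methylbut-3-en-2-yl]propanedioate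
Conditions: TBSCl, imidazole, DMF, 0 °C → rt
Reagents that add atoms: tert-butyl(chloro)dimethylsilane, CC(C)(C)[Si](C)(C)Cl
Why: Routine silylation of the primary alcohol, done at once so that 3 cannot lactonise onto a malonate ester; no stereocentre is touched.

Step 3
Reactants: 4 dimethyl 2-[(2S)-1-(TBS-oxy)-2-methylbut-3-en-2-yl]propanedioate
Product: 5 methyl (3R)-3-[(TBS-oxy)methyl]-3-methylpent-4-enoate
Conditions: LiCl, H2O, DMSO, 150 °C
Reagents that add atoms: none
Why: Krapcho dealkoxycarbonylation (chloride attacks the ester methyl, then decarboxylation); the quaternary centre is untouched and the descriptor changes only through CIP priorities.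

Step 4
Reactants: 5 methyl (3R)-3-[(TBS-oxy)methyl]-3-methylpent-4-enoate
Product: 6 (3R)-3-[(TBS-oxy)methyl]-3-methylpent-4-enal
Conditions: i-Bu2AlH (1.05 equiv), CH2Cl2, −78 °C
Reagents that add atoms: none
Why: Partial reduction of the ester by i-Bu2AlH stops at the aluminium hemiacetal at −78 °C and gives the aldehyde on work-up.

Step 5
Reactants: 6 (3R)-3-[(TBS-oxy)methyl]-3-methylpent-4-enal; 7 pent-1-en-3-one
Product: 9 (4R)-4-[(2S)-1-(TBS-oxy)-2-methylbut-3-en-2-yl]-2-methylcyclohex-2-en-1-one, via keto-aldehyde Michael adduct 8 (not isolated)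
Conditions: (S)-2-[methoxy(diphenyl)methyl]pyrrolidine (10 mol%), ethyl 3,4-dihydroxybenzoate (20 mol%), neat, 4 °C; then LiOH·H2O (0.3 equiv), i-PrOH, rt
Reagents that add atoms: none
Why: Enamine-catalysed Michael addition to the vinyl ketone, where the (S)-prolinol ether shields one enamine face and sets C5 by catalyst control, followed by intramolecular aldol condensation (organocatalytic Robinson annulation) to close ring A.

Step 6
Reactants: 9 (4R)-4-[(2S)-1-(TBS-oxy)-2-methylbut-3-en-2-yl]-2-methylcyclohex-2-en-1-one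
Product: 10 (1S,4R)-4-[(2S)-1-(TBS-oxy)-2-methylbut-3-en-2-yl]-2-methylcyclohex-2-en-1-ol
Conditions: (R)-2-methyl-CBS-oxazaborolidine (20 mol%), catecholborane (1.5 equiv), toluene, −78 °C
Reagents that add atoms: none
Why: Corey–Bakshi–Shibata reduction under reagent control gives the (S)-carbinol, with the hydroxyl cis to the C5 side chain; catecholborane leaves the vinyl group alone.

Step 7
Reactants: 10 (1S,4R)-4-[(2S)-1-(TBS-oxy)-2-methylbut-3-en-2-yl]-2-methylcyclohex-2-en-1-ol; 11 1,1-dimethoxy-N,N-dimethylpropan-1-amine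
Product: 13 2-[(1S,6R)-6-[(2S)-1-(TBS-oxy)-2-methylbut-3-en-2-yl]-2-methylcyclohex-2-en-1-yl]-N,N-dimethylpropanamide, via ketene N,O-acetal 12 (not isolated)
Conditions: xylenes, 140 °C, sealed tube
Reagents that add atoms: none
Why: Eschenmoser–Claisen rearrangement: the suprafacial [3,3] shift delivers C10 to C4 on the face that carried the C2 oxygen (cis to the C5 side chain) and moves the alkene to C2=C3; the new C10 centre forms as an epimer mixture that is erased in step 11.

Step 8
Reactants: 13 2-[(1S,6R)-6-[(2S)-1-(TBS-oxy)-2-methylbut-3-en-2-yl]-2-methylcyclohex-2-en-1-yl]-N,N-dimethylpropanamide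
Product: 14 4-[(1S,6R)-6-[(2S)-1-(TBS-oxy)-2-methylbut-3-en-2-yl]-2-methylcyclohex-2-en-1-yl]pent-1-en-3-one
Conditions: CH2=CHLi (1.5 equiv), THF, −78 °C; inverse quench into cold aqueous buffer
Reagents that add atoms: vinyllithium, [Li]C=C
Why: Acyl substitution of the tertiary amide: the tetrahedral lithium hemiaminal survives until the quench, so the vinyl ketone is released only on work-up and is not attacked a second time.

Step 9
Reactants: 14 4-[(1S,6R)-6-[(2S)-1-(TBS-oxy)-2-methylbut-3-en-2-yl]-2-methylcyclohex-2-en-1-yl]pent-1-en-3-one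
Product: 15 cis-fused 9-[(TBS-oxy)methyl]-4,5,9-trimethyl-1,2,4a,5,9,9a-hexahydro-6H-benzo[7]annulen-6-one (C9 ketone, C7=C8, C2=C3; H-4 and H-5 cis)
Conditions: second-generation Hoveyda–Grubbs catalyst RuCl2(H2IMes)(=CH-C6H4-2-O-i-Pr) (5 mol%), toluene (2 mM), 80 °C
Reagents that add atoms: none
Why: Ring-closing metathesis between the vinyl ketone and the vinyl group on C6 forms the cycloheptenone (ring B) with loss of ethene; the trisubstituted ring A alkene is inert, and the cis relationship set in steps 5–7 makes the ring fusion cis.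

Step 10
Reactants: 15 cis-fused bicyclic enone (C9 ketone)
Product: 16 cis-fused 9-[(TBS-oxy)methyl]-4,5,9-trimethyl-4a,5,9,9a-tetrahydro-1H-benzo[7]annulene-2,6-dione (C1 and C9 ketones)
Conditions: Rh2(cap)4 (cap = caprolactamate, 1 mol%), t-BuOOH (70% in water, 5 equiv), CH2Cl2, rt
Reagents that add atoms: tert-butyl hydroperoxide, CC(C)(C)OO
Why: Allylic C–H oxidation via a tert-butylperoxy radical takes the only accessible allylic CH2 (C1, next to the alkene CH) to the ketone, as in the conversion of 1-methylcyclohexenes to 3-methylcyclohex-2-enones; C4-H is tertiary and flanked by two substituents.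

Step 11
Reactants: 16 cis-fused bicyclic dienedione
Product: 18 6-[(TBS-oxy)methyl]-2,6,9-trimethyltricyclo[5.4.0.0(2,8)]undeca-4,9-diene-3,11-dione (15-TBS-oxy-longipina-2,7-diene-1,9-dione), via dilithium bis-enolate 17 (not isolated)
Conditions: LiN(i-Pr)2 (2.2 equiv), THF, −78 °C (16 added to the base); then Fe(acac)3 (2.2 equiv), −78 °C → rt, 5 mM
Reagents that add atoms: none
Why: Proposed new method: double kinetic deprotonation can only occur at C11 (α′ of the ring A enone) and C10 (α′ of the ring B enone, since C8 is vinylic and C6 quaternary); one-electron oxidation of bis-enolate 17 gives an α-keto radical that closes 4-exo onto the neighbouring enolate carbon held close by the cis ring fusion, the resulting ketyl being allylically stabilised and oxidised on to the ketone, so the two normally nucleophilic α-carbons are joined, the cyclobutane is closed and C10 (quaternary) and C11 are fixed because the bond can only form on the face that already carries C10; the closest known reactions are intramolecular oxidative enolate heterocoupling with Fe(acac)3 or copper bis(2-ethylhexanoate) and the oxidative cyclisation of adipate-type bis-enolates to cyclobutane-1,2-dicarbonyl compounds.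

Step 12
Reactants: 18 tricyclic dienedione
Product: 20 15-(TBS-oxy)-7-hydroxylongipin-2-ene-1,9-dione (7-OH on the face of CH3-14), via beta-boryl ketone 19 (not isolated)
Conditions: CuCl (5 mol%), NaOt-Bu (10 mol%), DPEphos (5 mol%), B2pin2 (1.1 equiv), MeOH (2 equiv), THF, rt; then H2O2 (30% aq), pH 7 phosphate buffer, 0 °C
Reagents that add atoms: hydrogen peroxide, OO
Why: Copper-catalysed conjugate borylation picks the cis-disubstituted cycloheptenone over the β,β-disubstituted ring A enone and adds boron to C7 anti to the bulkier CH2OTBS group on C6 (syn to CH3-14), and the C–B bond is oxidised with retention; neutral buffering avoids retro-aldol opening of the β-hydroxy ketone.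

Step 13
Reactants: 20 15-(TBS-oxy)-7-hydroxylongipin-2-ene-1,9-dione
Product: 21 15-(TBS-oxy)-7,9-dihydroxylongipin-2-en-1-one (7,9-anti diol)
Conditions: Me4NBH(OAc)3 (5 equiv), MeCN/AcOH (1:1), −30 °C
Reagents that add atoms: none
Why: Evans–Saksena reduction: the C7 alkoxy-borohydride delivers hydride intramolecularly to the same face of the C9 ketone, giving the 7,9-anti diol, while the C1 enone, which has no directing hydroxyl, is not reduced.

Step 14
Reactants: 21 15-(TBS-oxy)-7,9-dihydroxylongipin-2-en-1-one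
Product: 22 7,9,15-trihydroxylongipin-2-en-1-one
Conditions: HF·pyridine, THF/pyridine, 0 °C → rt
Reagents that add atoms: none
Why: Fluoride-driven cleavage of the primary silyl ether under non-basic conditions, which avoids any retro-aldol or epimerisation chemistry.

Step 15
Reactants: 22 7,9,15-trihydroxylongipin-2-en-1-one; 23 angelic acid [(2Z)-2-methylbut-2-enoic acid], of which three molecules are taken up per molecule of 22
Product: 24 CNP0266467.1, 7,9,15-tris(angeloyloxy)longipin-2-en-1-one
Conditions: 23 (9 equiv), 2,4,6-trichlorobenzoyl chloride (9 equiv), Et3N (9 equiv), toluene, rt, 2 h; then 22, toluene, 80 °C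
Reagents that add atoms: angelic acid (second and third molecules), C/C=C(/C)C(=O)O.C/C=C(/C)C(=O)O
Why: Threefold Yamaguchi esterification, one molecule of 23 per hydroxyl, each delivered through the mixed anhydride and run hot without a nucleophilic amine catalyst so that the (Z)-angelate does not isomerise to the tiglate; the excess of acylating agent drives acylation of the two neopentyl secondary hydroxyls as well as the primary one.

**Compound list**

1 | 2-methyl-2-vinyloxirane (isoprene monoepoxide, racemic) | CC1(CO1)C=C | starting material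
2 | dimethyl malonate | COC(=O)CC(=O)OC | starting material
3 | dimethyl 2-[(2S)-1-hydroxy-2-methylbut-3-en-2-yl]propanedioate | OC[C@](C=C)(C)C(C(=O)OC)C(=O)OC | intermediate
4 | dimethyl 2-[(2S)-1-(TBS-oxy)-2-methylbut-3-en-2-yl]propanedioate | CC(C)(C)[Si](C)(C)OC[C@](C=C)(C)C(C(=O)OC)C(=O)OC | intermediate
5 | methyl (3R)-3-[(TBS-oxy)methyl]-3-methylpent-4-enoate | CC(C)(C)[Si](C)(C)OC[C@](C=C)(C)CC(=O)OC | intermediate
6 | (3R)-3-[(TBS-oxy)methyl]-3-methylpent-4-enal | CC(C)(C)[Si](C)(C)OC[C@](C=C)(C)CC=O | intermediate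
7 | pent-1-en-3-one (ethyl vinyl ketone) | CCC(=O)C=C | starting material
8 | (2S)-2-[(2S)-1-(TBS-oxy)-2-methylbut-3-en-2-yl]-5-oxoheptanal | CC(C)(C)[Si](C)(C)OC[C@](C=C)(C)[C@@H](C=O)CCC(=O)CC | intermediate
9 | (4R)-4-[(2S)-1-(TBS-oxy)-2-methylbut-3-en-2-yl]-2-methylcyclohex-2-en-1-one | CC(C)(C)[Si](C)(C)OC[C@](C=C)(C)[C@@H]1CCC(=O)C(C)=C1 | intermediate
10 | (1S,4R)-4-[(2S)-1-(TBS-oxy)-2-methylbut-3-en-2-yl]-2-methylcyclohex-2-en-1-ol (OH cis to side chain) | CC(C)(C)[Si](C)(C)OC[C@](C=C)(C)[C@@H]1CC[C@H](O)C(C)=C1 | intermediate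
11 | 1,1-dimethoxy-N,N-dimethylpropan-1-amine | CCC(OC)(OC)N(C)C | starting material
12 | (1Z)-1-{[(1S,4R)-4-[(2S)-1-(TBS-oxy)-2-methylbut-3-en-2-yl]-2-methylcyclohex-2-en-1-yl]oxy}-N,N-dimethylprop-1-en-1-amine | CC(C)(C)[Si](C)(C)OC[C@](C=C)(C)[C@@H]1CC[C@H](O/C(=C\C)N(C)C)C(C)=C1 | intermediate
13 | 2-[(1S,6R)-6-[(2S)-1-(TBS-oxy)-2-methylbut-3-en-2-yl]-2-methylcyclohex-2-en-1-yl]-N,N-dimethylpropanamide (C10 epimers) | CC(C)(C)[Si](C)(C)OC[C@](C=C)(C)[C@@H]1CCC=C(C)[C@@H]1C(C)C(=O)N(C)C | intermediate
14 | 4-[(1S,6R)-6-[(2S)-1-(TBS-oxy)-2-methylbut-3-en-2-yl]-2-methylcyclohex-2-en-1-yl]pent-1-en-3-one (C10 epimers) | CC(C)(C)[Si](C)(C)OC[C@](C=C)(C)[C@@H]1CCC=C(C)[C@@H]1C(C)C(=O)C=C | intermediate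
15 | cis-fused 9-[(TBS-oxy)methyl]-4,5,9-trimethyl-1,2,4a,5,9,9a-hexahydro-6H-benzo[7]annulen-6-one (C10 epimers) | CC(C)(C)[Si](C)(C)OC[C@]1(C)[C@@H]2CCC=C(C)[C@@H]2C(C)C(=O)C=C1 | intermediate
16 | cis-fused 9-[(TBS-oxy)methyl]-4,5,9-trimethyl-4a,5,9,9a-tetrahydro-1H-benzo[7]annulene-2,6-dione (C10 epimers) | CC(C)(C)[Si](C)(C)OC[C@]1(C)[C@@H]2CC(=O)C=C(C)[C@@H]2C(C)C(=O)C=C1 | intermediate
17 | dilithium bis-enolate of 16 (C11=C1-OLi and C10=C9-OLi) | CC(C)(C)[Si](C)(C)OC[C@]1(C)[C@@H]2C=C(O[Li])C=C(C)[C@@H]2C(C)=C(O[Li])C=C1 | intermediate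
18 | 15-(TBS-oxy)longipina-2,7-diene-1,9-dione | CC(C)(C)[Si](C)(C)OC[C@]1(C)[C@@H]2[C@H]3C(=O)C=C(C)[C@@H]2[C@@]3(C)C(=O)C=C1 | intermediate
19 | 15-(TBS-oxy)-7-(pinacolatoboryl)longipin-2-ene-1,9-dione | CC(C)(C)[Si](C)(C)OC[C@]1(C)[C@@H]2[C@H]3C(=O)C=C(C)[C@@H]2[C@@]3(C)C(=O)C[C@H]1B1OC(C)(C)C(C)(C)O1 | intermediate
20 | 15-(TBS-oxy)-7-hydroxylongipin-2-ene-1,9-dione | CC(C)(C)[Si](C)(C)OC[C@]1(C)[C@@H]2[C@H]3C(=O)C=C(C)[C@@H]2[C@@]3(C)C(=O)C[C@H]1O | intermediate
21 | 15-(TBS-oxy)-7,9-dihydroxylongipin-2-en-1-one (7,9-anti) | CC(C)(C)[Si](C)(C)OC[C@]1(C)[C@@H]2[C@H]3C(=O)C=C(C)[C@@H]2[C@@]3(C)[C@H](O)C[C@H]1O | intermediate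
22 | 7,9,15-trihydroxylongipin-2-en-1-one | OC[C@]1(C)[C@@H]2[C@H]3C(=O)C=C(C)[C@@H]2[C@@]3(C)[C@H](O)C[C@H]1O | intermediate
23 | angelic acid, (2Z)-2-methylbut-2-enoic acid | C/C=C(/C)C(=O)O | starting material
24 | CNP0266467.1, [3,5-bis(angeloyloxy)-2,6,9-trimethyl-11-oxotricyclo[5.4.0.0(2,8)]undec-9-en-6-yl]methyl (2Z)-2-methylbut-2-enoate | C/C=C(/C)C(=O)OC[C@]1(C)[C@@H]2[C@H]3C(=O)C=C(C)[C@@H]2[C@@]3(C)[C@H](OC(=O)/C(C)=C\C)C[C@H]1OC(=O)/C(C)=C\C | target

**Step count and risks**

Total step count: 15. Longest linear sequence: 15 steps (from 1 to 24).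

The three steps most likely to fail:

Step 11 (oxidative bis-enolate coupling to the cyclobutane). The risks are intermolecular coupling and failure of the strained 4-exo closure. The fallback sets out from 16 and returns at 18, replacing the one-electron coupling by a two-electron alkylation with an enolonium equivalent. Kinetic mono-deprotonation at the less hindered α′-CH2 (LiN(i-Pr)2, 1.05 equiv, THF, −78 °C) and trapping with Me3SiCl give the C1-O-trimethylsilyl dienol ether F1. NBS (THF, −78 °C) brominates C11 from the face opposite the C4 and C5 substituents to give the 11-bromo ketone F2. KN(SiMe3)2 (THF, −78 → 0 °C) then forms the C10 enolate, which displaces bromide with inversion in a 4-exo-tet alkylation to give 18, as in keto-sulfonate cyclobutane closures of copaene-type skeletons.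

Step 10 (allylic oxidation). The risks are attack at C4-H or CH3-12 and over-oxidation. The fallback sets out from 15 and returns at 16, using a regiochemically unambiguous epoxide/selenoxide/transposition sequence. mCPBA (NaHCO3, CH2Cl2, 0 °C) epoxidises only the electron-rich C2=C3 alkene to give the 2,3-epoxide F3. PhSeNa [from (PhSe)2 and NaBH4, EtOH] opens it at the secondary carbon to give the 2-phenylselanyl-3-hydroxy compound F4; any selenide added reversibly to the cycloheptenone is expelled in the next oxidation. H2O2 (THF, 0 °C → rt) causes selenoxide syn-elimination, which can only go towards C1 because C3 has no hydrogen, giving the tertiary allylic alcohol F5. Pyridinium chlorochromate, [C5H5NH][CrO3Cl], in CH2Cl2 then effects the oxidative 1,3-transposition to enone 16.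

Step 12 (C7 hydroxylation). The risks are facial selectivity at C7, borylation of the ring A enone, and retro-aldol or elimination of the β-hydroxy ketone. The fallback sets out from 18 and returns at 20, going through an epoxy ketone instead of a boronate. Nucleophilic epoxidation (t-BuOOH, DBU, CH2Cl2, 0 °C) of the cis-disubstituted cycloheptenone, anti to CH2OTBS, gives the 7,8-epoxy ketone F6. Reductive cleavage of the Cα–O bond with Na[PhSeB(OEt)3] [(PhSe)2, NaBH4, EtOH, AcOH, 0 °C] under weakly acidic conditions gives 20.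

**Further compounds**

F1 | step 11 | C1-O-trimethylsilyl C1=C11 dienol ether of 16 | CC(C)(C)[Si](C)(C)OC[C@]1(C)[C@@H]2C=C(O[Si](C)(C)C)C=C(C)[C@@H]2C(C)C(=O)C=C1
F2 | step 11 | 11-bromo derivative of 16 (Br trans to the C5 side chain) | CC(C)(C)[Si](C)(C)OC[C@]1(C)[C@@H]2[C@@H](Br)C(=O)C=C(C)[C@@H]2C(C)C(=O)C=C1
F3 | step 10 | 2,3-epoxide of 15 | CC(C)(C)[Si](C)(C)OC[C@]1(C)[C@@H]2CCC3OC3(C)[C@@H]2C(C)C(=O)C=C1
F4 | step 10 | 3-hydroxy-2-(phenylselanyl) derivative of 15 | CC(C)(C)[Si](C)(C)OC[C@]1(C)[C@@H]2CCC([Se]c3ccccc3)C(C)(O)[C@@H]2C(C)C(=O)C=C1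
F5 | step 10 | tertiary allylic alcohol (3-hydroxy, C1=C2) derived from 15 | CC(C)(C)[Si](C)(C)OC[C@]1(C)[C@@H]2CC=CC(C)(O)[C@@H]2C(C)C(=O)C=C1
F6 | step 12 | 7,8-epoxy ketone of 18 (epoxide on the face of CH3-14) | CC(C)(C)[Si](C)(C)OC[C@]1(C)[C@@H]2[C@H]3C(=O)C=C(C)[C@@H]2[C@@]3(C)C(=O)[C@H]2O[C@@H]12
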